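**Retrosynthetic overview**

1. Ring A is the hexasubstituted benzene (C1 2-(3-methoxyphenyl)ethyl; C2, C4, C6 4-hydroxybenzyl; C3 OH; C5 OMe). The strategy rests on C5, an oxygen-bearing ring carbon between the benzyl-bearing C4 and C6: it is brought in as carbon monoxide, while the C3 oxygen arrives as a migrating ester, so the two ring A oxygens are formed already differentiated.
2. The last steps (benzyl ether hydrogenolysis, C3 pivalate cleavage, C5 O-methylation) lead back to a ring A phenol with free C5–OH and C3–OPiv.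
3. Ring A, the only ring formed, is closed by a rhodium-catalysed carbonylative (5+1) benzannulation (bonds C4–C5 and C5–C6) of a tertiary 3-pivaloyloxy-1,4-enyne C6=C1–C2(OPiv)–C3≡C4 that already carries all four carbon substituents.
4. The enyne ester comes from a cerium acetylide (C3≡C4 with its benzyl group) and an (E)-α-phenethyl enone (C2, C1, C6). The enone comes from a Weinreb amide and a benzylic Grignard reagent, and the (E)-C1=C6 alkene from a Wittig reaction of an α-phenethyl ester ylide with an arylacetaldehyde.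
5. The four outer benzene rings are bought: 4-(benzyloxy)benzyl chloride, 2-[4-(benzyloxy)phenyl]ethanol and 1-(3-bromopropyl)-3-methoxybenzene supply them.

Key step: step 10

Remark on the chemistry: the target has no stereocentre. The (E)-alkene set in step 4 and the racemic carbinol centre made in step 8 both disappear on aromatisation in step 10. The three aryl building blocks named in line 5 are assumed to be purchasable. Ring A locants are those of line 1.

**Route**

Step 1
Reactants: 1 1-(3-bromopropyl)-3-methoxybenzene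
Product: 2 [3-(3-methoxyphenyl)propyl](triphenyl)phosphonium bromide
Conditions: PPh3 (1.1 equiv), toluene, reflux
Reagents that add atoms: triphenylphosphine, c1ccc(P(c2ccccc2)c2ccccc2)cc1
Why: SN2 quaternisation of triphenylphosphine by an unhindered primary bromide (phosphonium salt formation) is routine, and the salt should crystallise from the hot solvent.

Step 2
Reactants: 2 [3-(3-methoxyphenyl)propyl](triphenyl)phosphonium bromide
Product: 5 methyl 4-(3-methoxyphenyl)-2-(triphenyl-λ5-phosphanylidene)butanoate, via ylide 3 (not isolated), via acylphosphonium chloride 4 (not isolated)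
Conditions: NaN(SiMe3)2 (1.0 equiv), THF, 0 °C; then ClCO2Me (0.5 equiv), −78 °C to rt
Reagents that add atoms: methyl chloroformate, COC(=O)Cl
Why: Bestmann C-acylation of a non-stabilised ylide, in which one equivalent of 3 is acylated to 4 and a second equivalent deprotonates 4 (transylidation) to the ester-stabilised ylide 5, the regenerated phosphonium salt being filtered off for reuse.

Step 3
Reactants: 6 2-[4-(benzyloxy)phenyl]ethanol
Product: 7 [4-(benzyloxy)phenyl]acetaldehyde
Conditions: Dess–Martin periodinane, CH2Cl2, 0 °C to rt; used at once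
Reagents that add atoms: none
Why: Dess–Martin oxidation of a primary alcohol stops at the aldehyde under near-neutral conditions that the enolisable arylacetaldehyde tolerates.

Step 4
Reactants: 5 methyl 4-(3-methoxyphenyl)-2-(triphenyl-λ5-phosphanylidene)butanoate; 7 [4-(benzyloxy)phenyl]acetaldehyde
Product: 8 methyl (E)-4-[4-(benzyloxy)phenyl]-2-[2-(3-methoxyphenyl)ethyl]but-2-enoate
Conditions: CH2Cl2, rt to 40 °C
Reagents that add atoms: none
Why: The Wittig reaction of an α-alkyl ester-stabilised ylide with an unhindered aldehyde gives the 2-alkyl-2-enoate with the ester trans to the β-substituent, which sets the (E)-C1=C6 geometry without added base that could move the double bond toward the aryl ring.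

Step 5
Reactants: 8 methyl (E)-4-[4-(benzyloxy)phenyl]-2-[2-(3-methoxyphenyl)ethyl]but-2-enoate
Product: 9 (E)-4-[4-(benzyloxy)phenyl]-N-methoxy-2-[2-(3-methoxyphenyl)ethyl]-N-methylbut-2-enamide
Conditions: MeNH(OMe)·HCl, AlMe3, CH2Cl2, 0 °C to reflux
Reagents that add atoms: N,O-dimethylhydroxylamine hydrochloride, CNOC.Cl
Why: Weinreb amidation of the ester with the aluminium amide made from AlMe3 and the amine hydrochloride is non-basic, so the γ-benzylic protons and the alkene position should stay untouched.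

Step 6
Reactants: 9 (E)-4-[4-(benzyloxy)phenyl]-N-methoxy-2-[2-(3-methoxyphenyl)ethyl]-N-methylbut-2-enamide; 10 4-(benzyloxy)benzyl chloride
Product: 12 (E)-1,5-bis[4-(benzyloxy)phenyl]-3-[2-(3-methoxyphenyl)ethyl]pent-3-en-2-one, via Grignard reagent 11 (not isolated)
Conditions: 10, Mg, THF, 0 °C (slow addition); then 9, THF, −20 to 0 °C; used promptly
Reagents that add atoms: none
Why: Weinreb ketone synthesis, in which the benzylic Grignard reagent adds once to the N-methoxy-N-methylamide and the ketone is released only on work-up, so over-addition and exposure of the enolisable ketone to the reagent are both avoided.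

Step 7
Reactants: 10 4-(benzyloxy)benzyl chloride
Product: 13 1-(benzyloxy)-4-(prop-2-yn-1-yl)benzene
Conditions: HC≡CMgBr (3 equiv), CuCl (10 mol %), THF, 50 °C
Reagents that add atoms: ethynylmagnesium bromide, C#C[Mg]Br
Why: The CuCl-catalysed coupling of a reactive benzylic halide with an alkynyl Grignard reagent is a standard route to 3-arylprop-1-ynes, and the excess of ethynyl reagent suppresses double benzylation.

Step 8
Reactants: 13 1-(benzyloxy)-4-(prop-2-yn-1-yl)benzene; 12 (E)-1,5-bis[4-(benzyloxy)phenyl]-3-[2-(3-methoxyphenyl)ethyl]pent-3-en-2-one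
Product: 16 (E)-1,7-bis[4-(benzyloxy)phenyl]-4-[4-(benzyloxy)benzyl]-5-[2-(3-methoxyphenyl)ethyl]hept-5-en-2-yn-4-ol (racemic), via lithium acetylide 14 (not isolated), via dichlorocerium acetylide 15 (not isolated)
Conditions: 13, n-BuLi (1.0 equiv), THF, −78 °C; anhydrous CeCl3, −78 °C; then 12, −78 °C
Reagents that add atoms: none
Why: Imamoto organocerium 1,2-addition, in which the weakly basic, oxophilic cerium acetylide adds to the carbonyl of the enolisable enone faster than it deprotonates it; the carbinol centre C2 forms as the racemate, which does not matter because it becomes an sp2 ring carbon in step 10.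

Step 9
Reactants: 16 (E)-1,7-bis[4-(benzyloxy)phenyl]-4-[4-(benzyloxy)benzyl]-5-[2-(3-methoxyphenyl)ethyl]hept-5-en-2-yn-4-ol; 17 pivaloyl chloride
Product: 19 (E)-1,7-bis[4-(benzyloxy)phenyl]-4-[4-(benzyloxy)benzyl]-5-[2-(3-methoxyphenyl)ethyl]hept-5-en-2-yn-4-yl 2,2-dimethylpropanoate (racemic), via lithium alkoxide 18 (not isolated)
Conditions: LiN(SiMe3)2 (1.1 equiv), THF, −78 °C; then 17, −78 °C to rt
Reagents that add atoms: none
Why: O-Acylation of a tertiary lithium alkoxide with an acyl chloride is the usual esterification of hindered tertiary propargylic alcohols, and the basic, non-ionising conditions avoid allylic or propargylic transposition.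

Step 10
Reactants: 19 (E)-1,7-bis[4-(benzyloxy)phenyl]-4-[4-(benzyloxy)benzyl]-5-[2-(3-methoxyphenyl)ethyl]hept-5-en-2-yn-4-yl 2,2-dimethylpropanoate; 20 carbon monoxide
Product: 23 2,4,6-tris[4-(benzyloxy)benzyl]-3-hydroxy-5-[2-(3-methoxyphenyl)ethyl]phenyl 2,2-dimethylpropanoate, via dienylketene 21 (not isolated), via cyclohexadienone 22 (not isolated)
Conditions: [Rh(CO)2Cl]2 (5 mol %), CO (20 atm), ClCH2CH2Cl, 80 °C
Reagents that add atoms: none
Why: Proposed new method: monovalent rhodium coordinates the C3≡C4 alkyne of 19, the pivalate carbonyl oxygen attacks C3 and the ester shifts from C2 to C3 (1,2-acyloxy migration), leaving a rhodium carbene at C4 conjugated through the new C2=C3 bond to the C1=C6 alkene. Migratory insertion of CO 20 into the carbene forms C4–C5 and gives dienylketene 21, whose thermal disrotatory 6π electrocyclisation onto the alkene terminus C6 forms C5–C6 and closes ring A as the six-membered carbocyclic dienone 22, and enolisation through the C6 hydrogen gives phenol 23 with the free hydroxyl at C5 and the pivalate at C3. The closest known reaction type is the rhodium-catalysed carbonylative (5+1) benzannulation of 3-acyloxy-1,4-enynes bearing a terminal alkyne, which gives resorcinol monoesters; untested here are the internal, alkyl-substituted alkyne and the fully substituted diene. No stereocentre is created, since the racemic centre C2 and the C1=C6 geometry are both erased on aromatisation, the (E)-alkene serving only to place hydrogen and not the benzyl group on the inner face at C6 during closure. The selectivity required is 1,2- over 1,3-acyloxy migration, because the 1,3-shift would give an allenyl pivalate (a vinylallene) open to carbonylative five-membered ring formation. The levers chosen are the bulky pivalate on a tertiary carbon and the conjugating alkene that stabilises the carbene, together with CO pressure that should capture the carbene irreversibly so that a reversibly formed allenyl ester can return to the productive path.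

Step 11
Reactants: 23 2,4,6-tris[4-(benzyloxy)benzyl]-3-hydroxy-5-[2-(3-methoxyphenyl)ethyl]phenyl 2,2-dimethylpropanoate
Product: 24 2,4,6-tris[4-(benzyloxy)benzyl]-3-methoxy-5-[2-(3-methoxyphenyl)ethyl]phenyl 2,2-dimethylpropanoate
Conditions: MeI, K2CO3, DMF, 40 °C
Reagents that add atoms: iodomethane, CI
Why: Williamson O-methylation of the only free phenol; the C3 oxygen is masked as the pivalate, which cannot migrate to the meta C5 oxygen, so the two ring A oxygens stay differentiated.

Step 12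
Reactants: 24 2,4,6-tris[4-(benzyloxy)benzyl]-3-methoxy-5-[2-(3-methoxyphenyl)ethyl]phenyl 2,2-dimethylpropanoate
Product: 25 2,4,6-tris[4-(benzyloxy)benzyl]-3-methoxy-5-[2-(3-methoxyphenyl)ethyl]phenol
Conditions: LiAlH4, THF, 0 °C to rt
Reagents that add atoms: none
Why: Hydride reduction of the ester cleaves the doubly ortho-substituted aryl pivalate to the phenoxide and neopentyl alcohol where alkoxide transesterification could be slow, and benzyl and methyl ethers are inert to the reagent.

Step 13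
Reactants: 25 2,4,6-tris[4-(benzyloxy)benzyl]-3-methoxy-5-[2-(3-methoxyphenyl)ethyl]phenol
Product: 26 2,4,6-tris(4-hydroxybenzyl)-3-methoxy-5-[2-(3-methoxyphenyl)ethyl]phenol (CNP0285788.0)
Conditions: H2 (1 atm), Pd/C (10 wt %), EtOAc/MeOH, rt
Reagents that add atoms: none
Why: Catalytic hydrogenolysis over Pd/C cleaves the three benzyl aryl ethers, while the diarylmethane carbons and the aryl methyl ethers are stable under these mild conditions.

**Compound list**

1 | 1-(3-bromopropyl)-3-methoxybenzene | COc1cccc(CCCBr)c1 | starting material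
2 | [3-(3-methoxyphenyl)propyl](triphenyl)phosphonium bromide | COc1cccc(CCC[P+](c2ccccc2)(c2ccccc2)c2ccccc2)c1.[Br-] | intermediate
3 | [3-(3-methoxyphenyl)propylidene](triphenyl)-λ5-phosphane (ylide, not isolated) | COc1cccc(CCC=P(c2ccccc2)(c2ccccc2)c2ccccc2)c1 | intermediate
4 | [1-methoxy-4-(3-methoxyphenyl)-1-oxobutan-2-yl](triphenyl)phosphonium chloride (not isolated) | COC(=O)C(CCc1cccc(OC)c1)[P+](c1ccccc1)(c1ccccc1)c1ccccc1.[Cl-] | intermediate
5 | methyl 4-(3-methoxyphenyl)-2-(triphenyl-λ5-phosphanylidene)butanoate | COC(=O)C(CCc1cccc(OC)c1)=P(c1ccccc1)(c1ccccc1)c1ccccc1 | intermediate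
6 | 2-[4-(benzyloxy)phenyl]ethanol | OCCc1ccc(OCc2ccccc2)cc1 | starting material
7 | [4-(benzyloxy)phenyl]acetaldehyde | O=CCc1ccc(OCc2ccccc2)cc1 | intermediate
8 | methyl (E)-4-[4-(benzyloxy)phenyl]-2-[2-(3-methoxyphenyl)ethyl]but-2-enoate | COC(=O)/C(CCc1cccc(OC)c1)=C/Cc1ccc(OCc2ccccc2)cc1 | intermediate
9 | (E)-4-[4-(benzyloxy)phenyl]-N-methoxy-2-[2-(3-methoxyphenyl)ethyl]-N-methylbut-2-enamide | CON(C)C(=O)/C(CCc1cccc(OC)c1)=C/Cc1ccc(OCc2ccccc2)cc1 | intermediate
10 | 4-(benzyloxy)benzyl chloride | ClCc1ccc(OCc2ccccc2)cc1 | starting material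
11 | [4-(benzyloxy)benzyl]magnesium chloride (not isolated) | Cl[Mg]Cc1ccc(OCc2ccccc2)cc1 | intermediate
12 | (E)-1,5-bis[4-(benzyloxy)phenyl]-3-[2-(3-methoxyphenyl)ethyl]pent-3-en-2-one | O=C(Cc1ccc(OCc2ccccc2)cc1)/C(CCc1cccc(OC)c1)=C/Cc1ccc(OCc2ccccc2)cc1 | intermediate
13 | 1-(benzyloxy)-4-(prop-2-yn-1-yl)benzene | C#CCc1ccc(OCc2ccccc2)cc1 | intermediate
14 | lithium 3-[4-(benzyloxy)phenyl]prop-1-yn-1-ide (not isolated) | [Li]C#CCc1ccc(OCc2ccccc2)cc1 | intermediate
15 | dichloro{3-[4-(benzyloxy)phenyl]prop-1-yn-1-yl}cerium (not isolated) | Cl[Ce](Cl)C#CCc1ccc(OCc2ccccc2)cc1 | intermediate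
16 | (E)-1,7-bis[4-(benzyloxy)phenyl]-4-[4-(benzyloxy)benzyl]-5-[2-(3-methoxyphenyl)ethyl]hept-5-en-2-yn-4-ol (racemic) | OC(C#CCc1ccc(OCc2ccccc2)cc1)(Cc1ccc(OCc2ccccc2)cc1)/C(CCc1cccc(OC)c1)=C/Cc1ccc(OCc2ccccc2)cc1 | intermediate
17 | pivaloyl chloride | CC(C)(C)C(=O)Cl | starting material
18 | lithium alkoxide of 16 (not isolated) | [Li]OC(C#CCc1ccc(OCc2ccccc2)cc1)(Cc1ccc(OCc2ccccc2)cc1)/C(CCc1cccc(OC)c1)=C/Cc1ccc(OCc2ccccc2)cc1 | intermediate
19 | (E)-1,7-bis[4-(benzyloxy)phenyl]-4-[4-(benzyloxy)benzyl]-5-[2-(3-methoxyphenyl)ethyl]hept-5-en-2-yn-4-yl 2,2-dimethylpropanoate (racemic) | CC(C)(C)C(=O)OC(C#CCc1ccc(OCc2ccccc2)cc1)(Cc1ccc(OCc2ccccc2)cc1)/C(CCc1cccc(OC)c1)=C/Cc1ccc(OCc2ccccc2)cc1 | intermediate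
20 | carbon monoxide | [C-]#[O+] | starting material
21 | (3E,5E)-2,4-bis[4-(benzyloxy)benzyl]-7-[4-(benzyloxy)phenyl]-5-[2-(3-methoxyphenyl)ethyl]-1-oxohepta-1,3,5-trien-3-yl 2,2-dimethylpropanoate (dienylketene, not isolated) | O=C=C(Cc1ccc(OCc2ccccc2)cc1)/C(OC(=O)C(C)(C)C)=C(Cc1ccc(OCc2ccccc2)cc1)\C(CCc1cccc(OC)c1)=C\Cc1ccc(OCc2ccccc2)cc1 | intermediate
22 | 2,4,6-tris[4-(benzyloxy)benzyl]-5-[2-(3-methoxyphenyl)ethyl]-3-oxocyclohexa-1,5-dien-1-yl 2,2-dimethylpropanoate (racemic, not isolated) | O=C1C(Cc2ccc(OCc3ccccc3)cc2)C(CCc2cccc(OC)c2)=C(Cc2ccc(OCc3ccccc3)cc2)C(OC(=O)C(C)(C)C)=C1Cc1ccc(OCc2ccccc2)cc1 | intermediate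
23 | 2,4,6-tris[4-(benzyloxy)benzyl]-3-hydroxy-5-[2-(3-methoxyphenyl)ethyl]phenyl 2,2-dimethylpropanoate | COc1cccc(CCc2c(Cc3ccc(OCc4ccccc4)cc3)c(OC(=O)C(C)(C)C)c(Cc3ccc(OCc4ccccc4)cc3)c(O)c2Cc2ccc(OCc3ccccc3)cc2)c1 | intermediate
24 | 2,4,6-tris[4-(benzyloxy)benzyl]-3-methoxy-5-[2-(3-methoxyphenyl)ethyl]phenyl 2,2-dimethylpropanoate | COc1cccc(CCc2c(Cc3ccc(OCc4ccccc4)cc3)c(OC(=O)C(C)(C)C)c(Cc3ccc(OCc4ccccc4)cc3)c(OC)c2Cc2ccc(OCc3ccccc3)cc2)c1 | intermediate
25 | 2,4,6-tris[4-(benzyloxy)benzyl]-3-methoxy-5-[2-(3-methoxyphenyl)ethyl]phenol | COc1cccc(CCc2c(Cc3ccc(OCc4ccccc4)cc3)c(O)c(Cc3ccc(OCc4ccccc4)cc3)c(OC)c2Cc2ccc(OCc3ccccc3)cc2)c1 | intermediate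
26 | 2,4,6-tris(4-hydroxybenzyl)-3-methoxy-5-[2-(3-methoxyphenyl)ethyl]phenol (CNP0285788.0) | COc1cccc(CCc2c(Cc3ccc(O)cc3)c(O)c(Cc3ccc(O)cc3)c(OC)c2Cc2ccc(O)cc2)c1 | target

**Step count**

Total: 13 steps. Longest linear sequence: 11 steps (1, 2, 4, 5, 6, 8, 9, 10, 11, 12, 13).

**Steps most likely to fail**

Step 10. The internal, alkyl-substituted propargylic pivalate may undergo 1,3-acyloxy migration faster than the 1,2-shift, so that material drains into an allenyl ester and carbonylative five-membered ring formation instead of the carbene–ketene path. The fallback uses known chemistry, sets out from enone 12 and rejoins the route at methyl ether 24. The alkyne is made terminal, which is the substrate class on which the carbonylative (5+1) benzannulation is established, and the C4 benzyl group is attached afterwards by cross-coupling. Addition of HC≡CMgBr premixed with CeCl3 to 12 (THF, −78 °C) should give (E)-3-[4-(benzyloxy)benzyl]-6-[4-(benzyloxy)phenyl]-4-[2-(3-methoxyphenyl)ethyl]hex-4-en-1-yn-3-ol F1. Treatment with LiN(SiMe3)2 and then pivaloyl chloride 17 should give (E)-3-[4-(benzyloxy)benzyl]-6-[4-(benzyloxy)phenyl]-4-[2-(3-methoxyphenyl)ethyl]hex-4-en-1-yn-3-yl 2,2-dimethylpropanoate F2. With [Rh(CO)2Cl]2 under CO 20 this should give 2,4-bis[4-(benzyloxy)benzyl]-5-hydroxy-3-[2-(3-methoxyphenyl)ethyl]phenyl 2,2-dimethylpropanoate F3, in which C4 carries hydrogen. NBS (CH2Cl2, −20 °C) should brominate C4, the only free ring A position and ortho to the free hydroxyl, to give 2,4-bis[4-(benzyloxy)benzyl]-6-bromo-5-hydroxy-3-[2-(3-methoxyphenyl)ethyl]phenyl 2,2-dimethylpropanoate F4. MeI and K2CO3 in DMF should give 2,4-bis[4-(benzyloxy)benzyl]-6-bromo-5-methoxy-3-[2-(3-methoxyphenyl)ethyl]phenyl 2,2-dimethylpropanoate F5. Negishi coupling of F5 with [4-(benzyloxy)benzyl]zinc chloride F6 (from 10, Zn and LiCl in THF) under Pd(OAc)2 and SPhos should give 24.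

Step 8. The acetylide may deprotonate the benzylic α-methylene or the γ-methylene of 12 instead of adding to the carbonyl, which would return 12 or its double-bond isomer after work-up. The fallback sets out from Weinreb amide 9 and rejoins at carbinol 16; it inverts the order of the two carbonyl additions so that the ketone that meets the second organometallic has no α-hydrogen. Lithium acetylide 14 (from 13 and n-BuLi) added to 9 at −78 °C should give (E)-1,7-bis[4-(benzyloxy)phenyl]-5-[2-(3-methoxyphenyl)ethyl]hept-5-en-2-yn-4-one F7. Grignard reagent 11 added to F7 at −78 °C should give 16 by 1,2-addition.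

Step 4. Olefination by the α-branched ylide may be slow enough for the arylacetaldehyde to self-condense, and the new double bond may drift out of conjugation toward the aryl ring or lose its (E) geometry. The fallback sets out from alkyne 13 and aldehyde 7 and rejoins at enone 12, replacing steps 1, 2, 4, 5 and 6. Lithium acetylide 14 added to 7 (THF, −78 °C) should give 1,5-bis[4-(benzyloxy)phenyl]pent-3-yn-2-ol F8. CuI-catalysed anti-carbomagnesiation of F8 with [2-(3-methoxyphenyl)ethyl]magnesium bromide F9 (from 3-methoxyphenethyl bromide and Mg) places the phenethyl group on the alkyne carbon next to the carbinol and magnesium on the remote carbon within a five-membered alkoxide chelate. Protonation should then give (E)-1,5-bis[4-(benzyloxy)phenyl]-3-[2-(3-methoxyphenyl)ethyl]pent-3-en-2-ol F10 with the required geometry. Dess–Martin oxidation of F10 should give 12.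

**Further compounds**

F1 | step 10 | (E)-3-[4-(benzyloxy)benzyl]-6-[4-(benzyloxy)phenyl]-4-[2-(3-methoxyphenyl)ethyl]hex-4-en-1-yn-3-ol | C#CC(O)(Cc1ccc(OCc2ccccc2)cc1)/C(CCc1cccc(OC)c1)=C/Cc1ccc(OCc2ccccc2)cc1
F2 | step 10 | (E)-3-[4-(benzyloxy)benzyl]-6-[4-(benzyloxy)phenyl]-4-[2-(3-methoxyphenyl)ethyl]hex-4-en-1-yn-3-yl 2,2-dimethylpropanoate | C#CC(OC(=O)C(C)(C)C)(Cc1ccc(OCc2ccccc2)cc1)/C(CCc1cccc(OC)c1)=C/Cc1ccc(OCc2ccccc2)cc1
F3 | step 10 | 2,4-bis[4-(benzyloxy)benzyl]-5-hydroxy-3-[2-(3-methoxyphenyl)ethyl]phenyl 2,2-dimethylpropanoate | COc1cccc(CCc2c(Cc3ccc(OCc4ccccc4)cc3)c(OC(=O)C(C)(C)C)cc(O)c2Cc2ccc(OCc3ccccc3)cc2)c1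
F4 | step 10 | 2,4-bis[4-(benzyloxy)benzyl]-6-bromo-5-hydroxy-3-[2-(3-methoxyphenyl)ethyl]phenyl 2,2-dimethylpropanoate | COc1cccc(CCc2c(Cc3ccc(OCc4ccccc4)cc3)c(OC(=O)C(C)(C)C)c(Br)c(O)c2Cc2ccc(OCc3ccccc3)cc2)c1
F5 | step 10 | 2,4-bis[4-(benzyloxy)benzyl]-6-bromo-5-methoxy-3-[2-(3-methoxyphenyl)ethyl]phenyl 2,2-dimethylpropanoate | COc1cccc(CCc2c(Cc3ccc(OCc4ccccc4)cc3)c(OC(=O)C(C)(C)C)c(Br)c(OC)c2Cc2ccc(OCc3ccccc3)cc2)c1
F6 | step 10 | [4-(benzyloxy)benzyl]zinc chloride | Cl[Zn]Cc1ccc(OCc2ccccc2)cc1
F7 | step 8 | (E)-1,7-bis[4-(benzyloxy)phenyl]-5-[2-(3-methoxyphenyl)ethyl]hept-5-en-2-yn-4-one | O=C(C#CCc1ccc(OCc2ccccc2)cc1)/C(CCc1cccc(OC)c1)=C/Cc1ccc(OCc2ccccc2)cc1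
F8 | step 4 | 1,5-bis[4-(benzyloxy)phenyl]pent-3-yn-2-ol (racemic) | OC(Cc1ccc(OCc2ccccc2)cc1)C#CCc1ccc(OCc2ccccc2)cc1
F9 | step 4 | [2-(3-methoxyphenyl)ethyl]magnesium bromide | COc1cccc(CC[Mg]Br)c1
F10 | step 4 | (E)-1,5-bis[4-(benzyloxy)phenyl]-3-[2-(3-methoxyphenyl)ethyl]pent-3-en-2-ol (racemic) | OC(Cc1ccc(OCc2ccccc2)cc1)/C(CCc1cccc(OC)c1)=C/Cc1ccc(OCc2ccccc2)cc1
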